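**Retrosynthetic overview**

- Target 17 ⇐ benzyl ether 16 ⇐ mono-isobutyrate 14 ⇐ lactone 7. The two CH2O-acyl arms on the tertiary carbinol carbon C8 are unmasked and acylated in turn: the lactone carbonyl becomes the CH2O-isobutyryl arm, the tert-butyl ester becomes the CH2O-(S)-2-methylbutanoyl arm.
- 7 ⇐ achiral aryl tartronate 6 by cutting the aryl O–C(=O) bond. The feature used: the phenol oxygen on the ring carbon ortho to C8 is 1,4-related to both carboxyl carbons (C9 and C10) on C8, so a five-membered benzofuran-2(3H)-one ring can close onto either of two enantiotopic esters, and choosing one makes C8 stereogenic.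
- 6 ⇐ m-cresol 4 + di-tert-butyl ketomalonate 3 (aryl–C8 bond ortho to the phenol); 3 ⇐ di-tert-butyl malonate 1.
- Ring order: the benzene ring is bought; the benzofuranone ring, the only ring made, is closed in step 4 and opened again by hydride in step 5.

Key step: step 4

Assumption: the sense of induction of the phosphoric acid on this new substrate cannot be taken from precedent. The (R)-catalyst is written; its mirror image is used if it should deliver the (S)-lactone. C8, C9 and C10 denote the carbinol carbon and its two arms.

**Route**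

Step 1
Reactants: 1 di-tert-butyl malonate
Product: 2 di-tert-butyl 2-diazomalonate
Conditions: 4-acetamidobenzenesulfonyl azide, Et3N, MeCN, 0 °C to rt
Reagents that add atoms: 4-acetamidobenzenesulfonyl azide, CC(=O)Nc1ccc(cc1)S(=O)(=O)N=[N+]=[N-]
Why: Regitz diazo transfer to the doubly activated methylene, the malonate enolate attacking the terminal azide nitrogen and the sulfonamide leaving.

Step 2
Reactants: 2 di-tert-butyl 2-diazomalonate
Product: 3 di-tert-butyl 2-oxomalonate
Conditions: dimethyldioxirane (acetone solution), Rh2(OAc)4 (1 mol%), CH2Cl2, 0 °C to rt; evaporate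
Reagents that add atoms: dimethyldioxirane, CC1(C)OO1
Why: Oxygen-atom transfer from the dioxirane to the diazo carbon (through the rhodium carbenoid) with loss of N2 is a known entry to vicinal tricarbonyl compounds and should give the ketone free of water, as step 3 requires.

Step 3
Reactants: 4 m-cresol; 3 di-tert-butyl 2-oxomalonate
Product: 6 di-tert-butyl 2-hydroxy-2-(2-hydroxy-4-methylphenyl)malonate, via bromomagnesium 3-methylphenolate 5 (not isolated)
Conditions: EtMgBr (1.0 equiv), Et2O, 0 °C; solvent exchanged for toluene; 3, −20 to 0 °C; ice-cold water work-up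
Reagents that add atoms: ethylmagnesium bromide, CC[Mg]Br (its MgBr stays in 5 only and is lost on work-up)
Why: Casiraghi-type ortho-specific hydroxyalkylation of a magnesium phenolate, in which magnesium binds the phenolate oxygen and the ketone in a six-membered chelate so that the C–C bond forms at the free ortho carbon para to the methyl group, while the cold temperature and the bulky tert-butyl esters should keep the adduct from lactonising.

Step 4
Reactants: 6 di-tert-butyl 2-hydroxy-2-(2-hydroxy-4-methylphenyl)malonate
Product: 7 tert-butyl (R)-3-hydroxy-6-methyl-2-oxo-2,3-dihydrobenzofuran-3-carboxylate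
Conditions: (R)-3,3'-bis(2,4,6-triisopropylphenyl)-1,1'-binaphthyl-2,2'-diyl hydrogen phosphate (10 mol%), CH2Cl2, 25 to 35 °C
Reagents that add atoms: none
Why: Proposed new method: the phosphoric acid is expected to act bifunctionally, its P–OH protonating one tert-butyl ester carbonyl while its P=O accepts the phenol O–H, so that the phenol oxygen adds to that carbonyl and the tetrahedral intermediate collapses with loss of tert-butanol to the aryl lactone. The closest known reaction type is the chiral-phosphoric-acid-catalysed desymmetrising lactonisation of hydroxyalkyl di-tert-butyl malonates; new here are the phenol as nucleophile (an aryl ester is formed) and the hydroxyl on the prochiral carbon. The benzofuran-2(3H)-one ring closes in the 5-exo-trig mode. The one new stereocentre (C3 of 7, C8 of the target) is set by the catalyst alone, whose two triisopropylphenyl walls should hold the aryl plane and the tertiary hydroxyl (a further hydrogen-bond contact) so that only one of the two enantiotopic esters lies within reach of the bound phenol. The step needs enantiotopic-group selectivity over a racemic background closure, and the two bulky tert-butyl esters, which should not lactonise at room temperature without a strong acid, secure that the catalysed path decides.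

Step 5
Reactants: 7 tert-butyl (R)-3-hydroxy-6-methyl-2-oxo-2,3-dihydrobenzofuran-3-carboxylate
Product: 9 tert-butyl (S)-2,3-dihydroxy-2-(2-hydroxy-4-methylphenyl)propanoate, via lactol 8 (not isolated)
Conditions: NaBH4 (2.5 equiv), THF/EtOH 4:1, −10 to 0 °C; aqueous work-up near pH 7
Reagents that add atoms: none
Why: Chemoselective borohydride reduction, the aryl ester with its phenoxide leaving group being far more electrophilic than the hindered tert-butyl ester, so that hydride opens the lactone to lactol 8 and reduces its aldehyde form to the primary alcohol, while C8, which bears no hydrogen, keeps its configuration (the descriptor changes only by priority).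

Step 6
Reactants: 9 tert-butyl (S)-2,3-dihydroxy-2-(2-hydroxy-4-methylphenyl)propanoate
Product: 10 tert-butyl (S)-2-[2-(benzyloxy)-4-methylphenyl]-2,3-dihydroxypropanoate
Conditions: BnBr (1.1 equiv), K2CO3 (1.5 equiv), acetone, rt
Reagents that add atoms: benzyl bromide, BrCc1ccccc1
Why: Williamson etherification that is selective for the phenol (pKa about 10) over the primary and tertiary alcohols under a weak carbonate base.

Step 7
Reactants: 10 tert-butyl (S)-2-[2-(benzyloxy)-4-methylphenyl]-2,3-dihydroxypropanoate; 11 isobutyryl chloride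
Product: 12 tert-butyl (S)-2-[2-(benzyloxy)-4-methylphenyl]-2-hydroxy-3-(isobutyryloxy)propanoate
Conditions: pyridine (1.5 equiv), CH2Cl2, −20 to 0 °C
Reagents that add atoms: none
Why: Acylation of the primary alcohol by an acid chloride, the tertiary hydroxyl next to the ester being too hindered and too electron-poor to compete at low temperature.

Step 8
Reactants: 12 tert-butyl (S)-2-[2-(benzyloxy)-4-methylphenyl]-2-hydroxy-3-(isobutyryloxy)propanoate
Product: 13 (S)-2-[2-(benzyloxy)-4-methylphenyl]-2-hydroxy-3-(isobutyryloxy)propanoic acid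
Conditions: TFA/CH2Cl2 1:4, 0 °C to rt
Reagents that add atoms: none
Why: Acidolysis of the tert-butyl ester with loss of isobutene, in which ionisation of the tertiary benzylic C–O bond is disfavoured by the adjacent carboxyl group and the primary isobutyrate and the aryl benzyl ether should tolerate TFA at room temperature.

Step 9
Reactants: 13 (S)-2-[2-(benzyloxy)-4-methylphenyl]-2-hydroxy-3-(isobutyryloxy)propanoic acid
Product: 14 (R)-2-[2-(benzyloxy)-4-methylphenyl]-2,3-dihydroxypropyl isobutyrate
Conditions: BH3·THF (3 equiv), THF, 0 °C to rt; MeOH quench, neutral aqueous work-up, used at once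
Reagents that add atoms: none
Why: Chemoselective borane reduction of a carboxylic acid (through its acyloxyborane, helped by the α-hydroxyl) in the presence of an ester; the product is a 1,3-diol monoester in which acyl migration would erode the configuration at C8, so it is kept neutral and cold and taken on directly.

Step 10
Reactants: 14 (R)-2-[2-(benzyloxy)-4-methylphenyl]-2,3-dihydroxypropyl isobutyrate; 15 (S)-2-methylbutanoic acid
Product: 16 (S)-2-[2-(benzyloxy)-4-methylphenyl]-2-hydroxy-3-(isobutyryloxy)propyl (S)-2-methylbutanoate
Conditions: N,N'-dicyclohexylcarbodiimide (1.3 equiv), 4-(dimethylamino)pyridine (0.1 equiv), CH2Cl2, 0 °C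
Reagents that add atoms: none
Why: Steglich esterification of the only primary hydroxyl, in which the low temperature and the catalytic amount of 4-(dimethylamino)pyridine should keep the α-stereocentre of the acid from epimerising and the tertiary hydroxyl stays free.

Step 11
Reactants: 16 (S)-2-[2-(benzyloxy)-4-methylphenyl]-2-hydroxy-3-(isobutyryloxy)propyl (S)-2-methylbutanoate
Product: 17 (S)-2-hydroxy-2-(2-hydroxy-4-methylphenyl)-3-(isobutyryloxy)propyl (S)-2-methylbutanoate
Conditions: H2 (1 atm), Pd/C (10%), EtOAc, rt
Reagents that add atoms: none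
Why: Hydrogenolysis of the aryl benzyl ether over palladium on carbon under neutral conditions, under which both esters and, in the absence of acid, the tertiary benzylic alcohol should be retained.

**Compound list**

1 | di-tert-butyl malonate | CC(C)(C)OC(=O)CC(=O)OC(C)(C)C | starting material
2 | di-tert-butyl 2-diazomalonate | CC(C)(C)OC(=O)C(=[N+]=[N-])C(=O)OC(C)(C)C | intermediate
3 | di-tert-butyl 2-oxomalonate (ketomalonate) | CC(C)(C)OC(=O)C(=O)C(=O)OC(C)(C)C | intermediate
4 | m-cresol (3-methylphenol) | Cc1cccc(O)c1 | starting material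
5 | bromomagnesium 3-methylphenolate | Cc1cccc(O[Mg]Br)c1 | intermediate
6 | di-tert-butyl 2-hydroxy-2-(2-hydroxy-4-methylphenyl)malonate | CC(C)(C)OC(=O)C(O)(C(=O)OC(C)(C)C)c1ccc(C)cc1O | intermediate
7 | tert-butyl (R)-3-hydroxy-6-methyl-2-oxo-2,3-dihydrobenzofuran-3-carboxylate | CC(C)(C)OC(=O)[C@@]1(O)C(=O)Oc2cc(C)ccc21 | intermediate
8 | tert-butyl (3S)-2,3-dihydroxy-6-methyl-2,3-dihydrobenzofuran-3-carboxylate (lactol, both configurations at C2) | CC(C)(C)OC(=O)[C@@]1(O)C(O)Oc2cc(C)ccc21 | intermediate
9 | tert-butyl (S)-2,3-dihydroxy-2-(2-hydroxy-4-methylphenyl)propanoate | CC(C)(C)OC(=O)[C@@](O)(CO)c1ccc(C)cc1O | intermediate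
10 | tert-butyl (S)-2-[2-(benzyloxy)-4-methylphenyl]-2,3-dihydroxypropanoate | CC(C)(C)OC(=O)[C@@](O)(CO)c1ccc(C)cc1OCc1ccccc1 | intermediate
11 | isobutyryl chloride | CC(C)C(=O)Cl | starting material
12 | tert-butyl (S)-2-[2-(benzyloxy)-4-methylphenyl]-2-hydroxy-3-(isobutyryloxy)propanoate | CC(C)(C)OC(=O)[C@@](O)(COC(=O)C(C)C)c1ccc(C)cc1OCc1ccccc1 | intermediate
13 | (S)-2-[2-(benzyloxy)-4-methylphenyl]-2-hydroxy-3-(isobutyryloxy)propanoic acid | OC(=O)[C@@](O)(COC(=O)C(C)C)c1ccc(C)cc1OCc1ccccc1 | intermediate
14 | (R)-2-[2-(benzyloxy)-4-methylphenyl]-2,3-dihydroxypropyl isobutyrate | OC[C@@](O)(COC(=O)C(C)C)c1ccc(C)cc1OCc1ccccc1 | intermediate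
15 | (S)-2-methylbutanoic acid | CC[C@H](C)C(=O)O | starting material
16 | (S)-2-[2-(benzyloxy)-4-methylphenyl]-2-hydroxy-3-(isobutyryloxy)propyl (S)-2-methylbutanoate | CC[C@H](C)C(=O)OC[C@@](O)(COC(=O)C(C)C)c1ccc(C)cc1OCc1ccccc1 | intermediate
17 | (S)-2-hydroxy-2-(2-hydroxy-4-methylphenyl)-3-(isobutyryloxy)propyl (S)-2-methylbutanoate | CC[C@H](C)C(=O)OC[C@@](O)(COC(=O)C(C)C)c1ccc(C)cc1O | target

**Step count and risks**

Total step count: 11. Longest linear sequence: 11 steps (from 1 to 17; 4, 11 and 15 are bought and enter at steps 3, 7 and 10).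

Steps most likely to fail:

1. Step 4 (proposed new method). The weakly nucleophilic phenol may close too slowly, or closure may run through an uncatalysed path, so that conversion or enantiotopic-group selection is poor. Fallback by known chemistry, setting out from 6 and coming back at 14: the phenol of 6 is benzylated (BnBr, K2CO3, acetone, rt) to di-tert-butyl 2-[2-(benzyloxy)-4-methylphenyl]-2-hydroxymalonate F1. Both esters are reduced (LiAlH4, THF, 0 °C) to the prochiral 2-[2-(benzyloxy)-4-methylphenyl]propane-1,2,3-triol F2. A lipase-catalysed desymmetrising acylation of the two enantiotopic primary hydroxyls (immobilised Candida antarctica lipase B or Burkholderia cepacia lipase, vinyl isobutyrate, tert-butyl methyl ether, rt, the enzyme chosen by screening for the (R)-monoester) then gives 14.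

2. Step 3. The hindered ketone may react sluggishly, the phenolate may attack through oxygen or at the ring carbon para to the hydroxyl, or the magnesium adduct may lactonise in the flask to racemic lactone. Fallback setting out from 3 and coming back at 6: commercial 2-bromo-5-methylphenol F3 is treated with n-BuLi (2.1 equiv, Et2O/THF, −78 to 0 °C), which deprotonates the phenol and exchanges bromine for lithium to give lithium 2-lithio-5-methylphenolate F4. Its aryl carbon adds to the ketone of 3 at −78 °C, and a cold neutral quench gives 6 with the ring position fixed by the halogen.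

3. Step 8. During acidolysis the tertiary benzylic alcohol may ionise, the tert-butyl cation may alkylate the electron-rich ring, or the benzyl ether may be lost. Fallback that avoids acid, setting out from 10 and coming back at 16: the primary hydroxyl of 10 is silylated (TBDPSCl, imidazole, CH2Cl2) to tert-butyl (S)-2-[2-(benzyloxy)-4-methylphenyl]-3-[(tert-butyldiphenylsilyl)oxy]-2-hydroxypropanoate F5. The ester is reduced (LiAlH4, THF, 0 °C) to (R)-2-[2-(benzyloxy)-4-methylphenyl]-3-[(tert-butyldiphenylsilyl)oxy]propane-1,2-diol F6. The new primary hydroxyl is esterified with 15 (N,N'-dicyclohexylcarbodiimide, catalytic 4-(dimethylamino)pyridine, CH2Cl2, 0 °C) to (R)-2-[2-(benzyloxy)-4-methylphenyl]-3-[(tert-butyldiphenylsilyl)oxy]-2-hydroxypropyl (S)-2-methylbutanoate F7. The silyl ether is cleaved without base (HF·pyridine, THF/pyridine, 0 °C) to (S)-2-[2-(benzyloxy)-4-methylphenyl]-2,3-dihydroxypropyl (S)-2-methylbutanoate F8, which is acylated at once with 11 (pyridine, CH2Cl2, −20 °C) to give 16.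

**Further compounds**

F1 | step 4 | di-tert-butyl 2-[2-(benzyloxy)-4-methylphenyl]-2-hydroxymalonate | CC(C)(C)OC(=O)C(O)(C(=O)OC(C)(C)C)c1ccc(C)cc1OCc1ccccc1
F2 | step 4 | 2-[2-(benzyloxy)-4-methylphenyl]propane-1,2,3-triol | OCC(O)(CO)c1ccc(C)cc1OCc1ccccc1
F3 | step 3 | 2-bromo-5-methylphenol (bought) | Cc1ccc(Br)c(O)c1
F4 | step 3 | lithium 2-lithio-5-methylphenolate | Cc1ccc([Li])c(O[Li])c1
F5 | step 8 | tert-butyl (S)-2-[2-(benzyloxy)-4-methylphenyl]-3-[(tert-butyldiphenylsilyl)oxy]-2-hydroxypropanoate | CC(C)(C)OC(=O)[C@@](O)(CO[Si](c1ccccc1)(c1ccccc1)C(C)(C)C)c1ccc(C)cc1OCc1ccccc1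
F6 | step 8 | (R)-2-[2-(benzyloxy)-4-methylphenyl]-3-[(tert-butyldiphenylsilyl)oxy]propane-1,2-diol | OC[C@@](O)(CO[Si](c1ccccc1)(c1ccccc1)C(C)(C)C)c1ccc(C)cc1OCc1ccccc1
F7 | step 8 | (R)-2-[2-(benzyloxy)-4-methylphenyl]-3-[(tert-butyldiphenylsilyl)oxy]-2-hydroxypropyl (S)-2-methylbutanoate | CC[C@H](C)C(=O)OC[C@@](O)(CO[Si](c1ccccc1)(c1ccccc1)C(C)(C)C)c1ccc(C)cc1OCc1ccccc1
F8 | step 8 | (S)-2-[2-(benzyloxy)-4-methylphenyl]-2,3-dihydroxypropyl (S)-2-methylbutanoate | CC[C@H](C)C(=O)OC[C@@](O)(CO)c1ccc(C)cc1OCc1ccccc1
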